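## The problem

1. Target 13 is (2S)-5,4'-dihydroxy-7,3'-dimethoxy-6,8-diprenylflavanone. It is a chroman-4-one (ring C: O1, C2, C3, C4, C4a, C8a) fused to benzene ring A, and it carries the guaiacyl ring B at C2.
2. Ring A is hexasubstituted (acyl C4 on C4a, OH on C5, prenyl on C6, OMe on C7, prenyl on C8, O1 on C8a). No simple building block has this pattern, the three oxygens must end in three different states, and intermolecular C-prenylation of phloroglucinol-type rings spreads over O-, mono-, di- and geminal alkylation.
3. C2 is the only stereocentre, so nothing in the molecule can control it. It has to come from a catalyst or a reagent.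
4. C2 is also labile. It is benzylic, β to the C4 ketone and para to the 4'-OH, so base opens ring C by retro-oxa-Michael reaction (E1cB, or through the para-quinone methide) and recloses it to the racemate. Closing O1–C2 is therefore a reversible way to set it.
5. Both prenyl groups lie ortho to phenolic oxygens. Strong Brønsted or Lewis acids close them to chromans, oxidants give chromenes, and hydrogenation saturates them. This excludes benzyl ethers, hot acid deprotection and late Lewis-acid demethylation.
6. The feature that opens the plan is the local mirror plane of ring A through C4a and C7. C6 and C8 carry the same prenyl group, and each lies ortho to one of the two oxygens (O5 on C5, O1 on C8a) that flank C4a. Each C-prenyl group is therefore the [3,3] image of an O-bound 1,1-dimethylallyl group whose only open ortho position is exactly C6 or C8.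
7. A second feature completes it. C2 is the β-carbon of the C4 carbonyl and holds ring B by a C–C bond, so removing ring B leaves a flat, achiral chromone.

## Retrosynthesis

**13 ⇒ 12 (O4'–Si).** The route uses one protecting group, a silyl ether on the 4'-oxygen.
- A free para-phenol would open the quinone methide channel for racemisation during the C–C bond formation.
- It would also make the boron reagent prone to protodeboronation.
- Benzyl needs hydrogen and acetals need acid, whereas the silyl ether falls to buffered fluoride.
- The forward step only has to stay non-basic.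

**12 ⇒ 8 + 11 (C2–C1').**
- The neighbouring cut O1–C2 gives a reversible C–O closure.
- The neighbouring cut C2–H would need hydride delivery to a less electrophilic, 2-aryl-substituted pyranone that holds ring B from the start.
- Cutting C2–C1' makes the stereocentre in an irreversible C–C bond formation, splits the molecule into two parts of similar size, and leaves chromone 8 achiral.
- All heat and base therefore fall before any stereocentre exists.
- The forward reaction must choose the C2=C3 bond over two trisubstituted alkenes, choose one face of C2 under ligand control, and run near neutrality.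

**8 ⇒ 5 by way of 7 and 6 (O1–C2, C6–CH2, C8–CH2; the key step).** Three bonds are cut at once.
- An intermolecular prenyl electrophile could not tell C from O or mono from poly.
- A linear O-prenyl ether would deliver the reversed (1,1-dimethylallyl) group.
- O7 could feed only one position at a time and is needed as OMe.
- Tertiary allyl ethers on O5 and O1 each have a single open ortho carbon and give the linear prenyl group by allyl inversion.
- Their departure frees exactly the phenols that ring C closure needs.
- Precursor 5 has a mirror-symmetric arene with two free CH positions and only O-substituents.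
- The forward step has to be concerted (no ionisation of the tertiary ethers) and has to expel the amine irreversibly.

**5 ⇒ 4 (C2=C3).**
- The one-carbon unit that becomes C2 is joined to the acetyl methyl group (future C3).
- This is done while both phenols are still masked, so ring closure cannot start early and the phenols cannot be alkylated by the reagent.
- The forward reaction must run below the temperature at which the ethers shift.

**4 ⇒ 3 + 2, and 2 ⇒ 1 (two O–C bonds).**
- Ketone 3 is commercial and already holds the C7 methyl ether, so O7 is differentiated by purchase.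
- Its two hydroxyl groups are equivalent and receive the same group.
- Carbonate 2, made from alcohol 1, is the ionisable source of the 1,1-dimethylallyl unit.
- The forward reaction must attack the substituted allyl terminus and must reach the second, hydrogen-bonded hydroxyl group.

**11 ⇒ 10 ⇒ 9 (C1'–B, O–Si).**
- Ring B comes from commercial bromophenol 9, in which the bromine marks C1' para to the oxygen.
- No regiochemical question arises.

## Roads not taken

Alternative 1: cut O1–C2, the most obvious plan.
- An aldol condensation of a C-prenylated ring A methyl ketone with the ring B aldehyde would give chalcone A1. A chiral base or hydrogen-bond donor would then close it by intramolecular oxa-Michael addition.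
- The closure is reversible under the conditions that catalyse it, so the enantiomeric purity drifts towards the racemate.
- High selectivity in this reaction class depends on an extra activating group at C3, which must be installed and removed.
- A1 also needs the unselective intermolecular C-prenylation, and a strongly basic condensation that forces protection of three phenols with groups that must later leave without acid.
- The chosen plan forms the stereocentre irreversibly and uses one protecting group.

Alternative 2: cut C6–CH2 and C8–CH2 on a finished flavanone.
- An enantioenriched 6,8-unsubstituted core would be iodinated twice to A2 and coupled twice with a prenyl tin or boron reagent under palladium catalysis.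
- Ring B is as electron-rich as ring A and competes for the halogen.
- Both C–I bonds are flanked on both sides.
- Allyl metals raise the linear-versus-branched question twice.
- The labile C2 centre has to survive three or more further steps with heat and base.
- The asymmetric synthesis of the core is still needed, so nothing is saved.

Alternative 3: build ring A last.
- A vinylketene would be made by photochemical Wolff rearrangement of the enantiopure dihydropyranone diazoketone A3. It would combine with ynol ether A4 by [2+2] addition, four-electron ring opening and six-electron closure, which would give 12 directly.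
- The polarity of ketene and ynol ether would place every substituent of ring A.
- The idea is attractive, but A3 is hardly simpler than the product. It needs an asymmetric hetero-Diels–Alder reaction, acylation at C6 of the pyranone and a diazo transfer.
- Its carbene has an allylic CH2 next to it, which invites a 1,2-hydride shift.
- The stereocentre would pass through light and heat.
- The run-up would cost more than the key step gains.

Key step: step 4

Assumption: the descriptor in the SMILES string is read as (2S) (O1 > C1' > C3 > H). Flavanone numbering is used throughout, and prenyl means 3-methylbut-2-en-1-yl.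

## Steps

Step 1
Reactants: 1 2-methylbut-3-en-2-ol
Product: 2 tert-butyl (2-methylbut-3-en-2-yl) carbonate
Conditions: n-BuLi (1.0 equiv), THF, −78 to 0 °C; Boc2O (1.05 equiv), 0 °C to rt; H2O work-up
Reagents that add atoms: di-tert-butyl dicarbonate, CC(C)(C)OC(=O)OC(=O)OC(C)(C)C
Why: Alkoxycarbonylation of a lithium alkoxide with Boc2O; prior deprotonation keeps the medium free of acid, so the tertiary allylic alcohol should not transpose, and the carbonate is the leaving group that step 2 needs.

Step 2
Reactants: 3 1-(2,6-dihydroxy-4-methoxyphenyl)ethan-1-one; 2 tert-butyl (2-methylbut-3-en-2-yl) carbonate (3 equiv)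
Product: 4 1-{4-methoxy-2,6-bis[(2-methylbut-3-en-2-yl)oxy]phenyl}ethan-1-one
Conditions: Pd(PPh3)4 (5 mol %), THF, 0–5 °C, dark; concentration below 30 °C
Reagents that add atoms: none
Why: Decarboxylative Tsuji–Trost O-allylation: zerovalent palladium ionises 2 to the 1,1-dimethyl-π-allylpalladium cation, CO2 and tert-butoxide, which deprotonates the phenol. Under kinetic control at low temperature phenoxides attack the substituted allyl terminus, a known entry to aryl 1,1-dimethylallyl ethers, and the mirror symmetry of 3 means both hydroxyl groups need the same treatment.

Step 3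
Reactants: 4 1-{4-methoxy-2,6-bis[(2-methylbut-3-en-2-yl)oxy]phenyl}ethan-1-one
Product: 5 (E)-3-(dimethylamino)-1-{4-methoxy-2,6-bis[(2-methylbut-3-en-2-yl)oxy]phenyl}prop-2-en-1-one
Conditions: t-BuOCH(NMe2)2 (2 equiv), PhMe, 60 °C; volatiles removed in vacuo
Reagents that add atoms: tert-butoxybis(dimethylamino)methane (Bredereck's reagent), CC(C)(C)OC(N(C)C)N(C)C
Why: Aminomethylenation of a methyl ketone (enaminone synthesis); the reagent releases tert-butoxide and a formamidinium ion and should react well below the temperature at which the ethers shift. With both phenols masked, neither early ring closure nor O-alkylation can occur, and the push–pull alkene settles as the E isomer.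

Step 4
Reactants: 5 (E)-3-(dimethylamino)-1-{4-methoxy-2,6-bis[(2-methylbut-3-en-2-yl)oxy]phenyl}prop-2-en-1-one
Product: 8 5-hydroxy-7-methoxy-6,8-bis(3-methylbut-2-en-1-yl)-4H-chromen-4-one, via mono-shifted phenol 6 (not isolated), via doubly shifted enaminone 7 (not isolated)
Conditions: PhMe (0.05 M, degassed), 125 °C, sealed tube; then AcOH–PhMe 1:4, 60 °C
Reagents that add atoms: none
Why: Heating should trigger two concerted suprafacial [3,3]-sigmatropic shifts (aromatic Claisen rearrangement) through chair-like transition states: each O–CMe2 bond breaks while the CH2 terminus bonds to the free ortho carbon, the ortho-dienone tautomerises to the phenol, and allyl inversion turns the tertiary ether into the linear prenyl group (5 to 6 to 7). The closest known reaction types are the Claisen rearrangement of aryl 1,1-dimethylallyl ethers to ortho-prenylphenols and the cyclisation of o-hydroxyaryl enaminones to chromones, here run in one flask. Ring C closes by 6-endo-trig addition of a released phenol oxygen to the enaminone β-carbon followed by loss of dimethylamine (vinylogous addition–elimination), and acetic acid protonates the amine and so blocks the reverse opening of the pyranone. No stereocentre is formed and 8 is achiral. The selectivity needed is regiochemical, and the substrate secures it: each ether oxygen has one open ortho carbon (future C6 or C8), the other ortho carbon is the acyl-bearing C4a and the para carbon bears OMe, so a shift to C4a gives a dienone that cannot enolise and can only return. The two ethers of 5 are related by the local mirror plane and the two phenols of 7 are exchanged by rotation about the aryl–carbonyl bond, so neither the order of the three events nor the choice of the closing oxygen matters; all paths lead to 8, and the oxygen left over becomes the hydrogen-bonded 5-OH. The geminal methyl groups lower the barrier, which should keep the temperature below the range in which o-prenylphenols rearrange further, and the basic enaminone buffers traces of acid that would ionise the tertiary ethers.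

Step 5
Reactants: 9 4-bromo-2-methoxyphenol
Product: 10 (4-bromo-2-methoxyphenoxy)(tert-butyl)dimethylsilane
Conditions: TBSCl (1.1 equiv), imidazole (2.2 equiv), DMF, rt
Reagents that add atoms: tert-butyldimethylsilyl chloride, CC(C)(C)[Si](C)(C)Cl
Why: Standard imidazole-promoted O-silylation of a phenol; the aryl bromide is inert.

Step 6
Reactants: 10 (4-bromo-2-methoxyphenoxy)(tert-butyl)dimethylsilane
Product: 11 {4-[(tert-butyldimethylsilyl)oxy]-3-methoxyphenyl}boronic acid
Conditions: n-BuLi (1.05 equiv), THF, −78 °C; B(Oi-Pr)3 (1.5 equiv), −78 °C to rt; 1 M aq. HCl, 0 °C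
Reagents that add atoms: triisopropyl borate, CC(C)OB(OC(C)C)OC(C)C; water, O
Why: Bromine–lithium exchange, borylation and hydrolysis of the borate; the lithium sits para to the silyl ether, so no O-to-C silyl shift is at hand, and a brief cold acid quench spares the aryl silyl ether.

Step 7
Reactants: 8 5-hydroxy-7-methoxy-6,8-bis(3-methylbut-2-en-1-yl)-4H-chromen-4-one; 11 {4-[(tert-butyldimethylsilyl)oxy]-3-methoxyphenyl}boronic acid (3 equiv)
Product: 12 (2S)-2-{4-[(tert-butyldimethylsilyl)oxy]-3-methoxyphenyl}-5-hydroxy-7-methoxy-6,8-bis(3-methylbut-2-en-1-yl)-2,3-dihydro-4H-chromen-4-one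
Conditions: [RhCl(C2H4)2]2 (2.5 mol %), (1S,4S)-2,5-diphenylbicyclo[2.2.2]octa-2,5-diene (5.5 mol %), KOH (10 mol %), PhMe–H2O 10:1, 45 °C
Reagents that add atoms: none
Why: Hayashi–Miyaura asymmetric 1,4-addition, known on chromones: the aryl group passes from boron to monovalent rhodium, adds across C2=C3, and the oxa-π-allyl rhodium species is protonated, so the C2–C1' bond forms irreversibly while the unactivated prenyl alkenes stay untouched. The twofold-symmetric chiral diene should expose the Re face of C2 and give (2S), by analogy with the (S,S)-diene giving (S)-3-arylcyclohexanones (O1 takes the place of the ring CH2 without changing the spatial arrangement or the descriptor); the antipodal ligand is equally available should the sense prove opposite. The excess boronic acid keeps the medium close to neutral, which guards C2 against ring opening.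

Step 8
Reactants: 12 (2S)-2-{4-[(tert-butyldimethylsilyl)oxy]-3-methoxyphenyl}-5-hydroxy-7-methoxy-6,8-bis(3-methylbut-2-en-1-yl)-2,3-dihydro-4H-chromen-4-one
Product: 13 (2S)-5-hydroxy-2-(4-hydroxy-3-methoxyphenyl)-7-methoxy-6,8-bis(3-methylbut-2-en-1-yl)-2,3-dihydro-4H-chromen-4-one
Conditions: n-Bu4NF (1.1 equiv), AcOH (1.2 equiv), THF, 0 °C
Reagents that add atoms: none
Why: Fluoride cleavage of an aryl silyl ether; acetic acid protonates the phenoxide as it forms, so the medium should never become basic enough for the retro-oxa-Michael reaction, and C2 and the prenyl groups are not touched.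

## Compound list

1 | 2-methylbut-3-en-2-ol | C=CC(C)(C)O | starting material
2 | tert-butyl (2-methylbut-3-en-2-yl) carbonate | C=CC(C)(C)OC(=O)OC(C)(C)C | intermediate
3 | 1-(2,6-dihydroxy-4-methoxyphenyl)ethan-1-one | CC(=O)c1c(O)cc(OC)cc1O | starting material
4 | 1-{4-methoxy-2,6-bis[(2-methylbut-3-en-2-yl)oxy]phenyl}ethan-1-one | CC(=O)c1c(OC(C)(C)C=C)cc(OC)cc1OC(C)(C)C=C | intermediate
5 | (E)-3-(dimethylamino)-1-{4-methoxy-2,6-bis[(2-methylbut-3-en-2-yl)oxy]phenyl}prop-2-en-1-one | CN(C)/C=C/C(=O)c1c(OC(C)(C)C=C)cc(OC)cc1OC(C)(C)C=C | intermediate
6 | (E)-3-(dimethylamino)-1-{2-hydroxy-4-methoxy-3-(3-methylbut-2-en-1-yl)-6-[(2-methylbut-3-en-2-yl)oxy]phenyl}prop-2-en-1-one | CN(C)/C=C/C(=O)c1c(O)c(CC=C(C)C)c(OC)cc1OC(C)(C)C=C | intermediate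
7 | (E)-1-[2,6-dihydroxy-4-methoxy-3,5-bis(3-methylbut-2-en-1-yl)phenyl]-3-(dimethylamino)prop-2-en-1-one | CN(C)/C=C/C(=O)c1c(O)c(CC=C(C)C)c(OC)c(CC=C(C)C)c1O | intermediate
8 | 5-hydroxy-7-methoxy-6,8-bis(3-methylbut-2-en-1-yl)-4H-chromen-4-one | COc1c(CC=C(C)C)c(O)c2c(=O)ccoc2c1CC=C(C)C | intermediate
9 | 4-bromo-2-methoxyphenol | COc1cc(Br)ccc1O | starting material
10 | (4-bromo-2-methoxyphenoxy)(tert-butyl)dimethylsilane | COc1cc(Br)ccc1O[Si](C)(C)C(C)(C)C | intermediate
11 | {4-[(tert-butyldimethylsilyl)oxy]-3-methoxyphenyl}boronic acid | COc1cc(B(O)O)ccc1O[Si](C)(C)C(C)(C)C | intermediate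
12 | (2S)-2-{4-[(tert-butyldimethylsilyl)oxy]-3-methoxyphenyl}-5-hydroxy-7-methoxy-6,8-bis(3-methylbut-2-en-1-yl)-2,3-dihydro-4H-chromen-4-one | COc1cc([C@@H]2CC(=O)c3c(O)c(CC=C(C)C)c(OC)c(CC=C(C)C)c3O2)ccc1O[Si](C)(C)C(C)(C)C | intermediate
13 | (2S)-5-hydroxy-2-(4-hydroxy-3-methoxyphenyl)-7-methoxy-6,8-bis(3-methylbut-2-en-1-yl)-2,3-dihydro-4H-chromen-4-one | COc1cc([C@@H]2CC(=O)c3c(O)c(CC=C(C)C)c(OC)c(CC=C(C)C)c3O2)ccc1O | target

## Step count and least certain steps

Total step count: 8. Longest linear sequence: 6 (steps 1, 2, 3, 4, 7, 8); counted from ketone 3 it is 5 steps.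

**Step 4 (key step).**
- Most likely failures:
  - heterolysis of the tertiary allyl–oxygen bonds with loss of the C5 unit, instead of the concerted shift;
  - thermal decay of the enaminone before both shifts are over;
  - incomplete ring closure, because the released amine reopens the pyranone.
- Fallback: the cascade is taken apart and the order of events is reversed.
  - It sets out from 4. Thermolysis of the plain ketone (PhMe or N,N-diethylaniline, 120–130 °C), which holds no heat-sensitive group, should give 1-[2,6-dihydroxy-4-methoxy-3,5-bis(3-methylbut-2-en-1-yl)phenyl]ethan-1-one F1.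
  - Aminomethylenation of F1 with Me2NCH(OMe)2 (PhMe, 80 °C), a standard reaction of o-hydroxyacetophenones, leads to 7.
  - Compound 7 is closed with AcOH, and the route is rejoined at 8.

**Step 2.**
- Most likely failures:
  - attack at the unsubstituted allyl terminus;
  - C-allylation of the electron-rich ring;
  - stalling after the first etherification, because the remaining hydroxyl group is hydrogen-bonded to the ketone and crowded;
  - re-ionisation of the product by the catalyst.
- Fallback: the ionisable tertiary ether is given up, and the methyl groups are added at the end by metathesis.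
  - It sets out from 3. Allyl bromide, K2CO3, DMF, 60 °C should give 1-[4-methoxy-2,6-bis(prop-2-en-1-yloxy)phenyl]ethan-1-one F2.
  - Me2NCH(OMe)2 at 110 °C should give (E)-3-(dimethylamino)-1-[4-methoxy-2,6-bis(prop-2-en-1-yloxy)phenyl]prop-2-en-1-one F3.
  - Thermolysis at 190–200 °C in N,N-diethylaniline and then AcOH should give 5-hydroxy-7-methoxy-6,8-di(prop-2-en-1-yl)-4H-chromen-4-one F4.
  - Double cross metathesis with 2-methylbut-2-ene (second-generation Grubbs catalyst, RuCl2(PCy3)(H2IMes)(=CHPh), CH2Cl2, 40 °C) comes back to the route at 8.

**Step 7.**
- Most likely failures: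
  - slow turnover, because the 5-OH/C4=O pair binds rhodium as an O,O-chelate of the acetylacetonate type, so that protodeboronation outruns addition;
  - poor facial selectivity on this crowded chromone;
  - erosion of the enantiomeric purity by ring opening if higher temperature is needed.
- Fallback: bond formation and stereocontrol are separated.
  - It sets out from 8 and 11. Forcing, achiral conditions ([Rh(OH)(cod)]2, dioxane–H2O, 90 °C), under which racemisation no longer matters, should give racemic 2-{4-[(tert-butyldimethylsilyl)oxy]-3-methoxyphenyl}-5-hydroxy-7-methoxy-6,8-bis(3-methylbut-2-en-1-yl)-2,3-dihydro-4H-chromen-4-one F5.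
  - Kinetic resolution by asymmetric transfer hydrogenation (RhCl(Cp*)[(R,R)-TsDPEN], HCO2H–Et3N 5:2, EtOAc, rt), a known resolution of flavanones that leaves alkenes alone, should reduce the (2R) antipode. The product is the cis alcohol (2R,4R)-2-{4-[(tert-butyldimethylsilyl)oxy]-3-methoxyphenyl}-7-methoxy-6,8-bis(3-methylbut-2-en-1-yl)chromane-4,5-diol F6.
  - F6 is removed by chromatography, and the unreduced (2S) ketone is 12.
  - The price is that at most half of the material is used.

**Step 8.**
- Most likely failure: partial loss of configuration. Fluoride or the nascent 4'-phenoxide acts as a base and opens ring C through the quinone methide channel.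
- Fallback: the step is removed instead of tuned.
  - It sets out from 8, which is arylated with commercial 2-methoxy-4-(4,4,5,5-tetramethyl-1,3,2-dioxaborolan-2-yl)phenol.
  - The catalyst is the preformed hydroxorhodium complex of the same diene, used without added base (dioxane–H2O, 40 °C).
  - The route is rejoined directly at 13. No new compound is made, and steps 5, 6 and 8 fall away.

## Further compounds

F1 | step 4 | 1-[2,6-dihydroxy-4-methoxy-3,5-bis(3-methylbut-2-en-1-yl)phenyl]ethan-1-one | CC(=O)c1c(O)c(CC=C(C)C)c(OC)c(CC=C(C)C)c1O
F2 | step 2 | 1-[4-methoxy-2,6-bis(prop-2-en-1-yloxy)phenyl]ethan-1-one | CC(=O)c1c(OCC=C)cc(OC)cc1OCC=C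
F3 | step 2 | (E)-3-(dimethylamino)-1-[4-methoxy-2,6-bis(prop-2-en-1-yloxy)phenyl]prop-2-en-1-one | CN(C)/C=C/C(=O)c1c(OCC=C)cc(OC)cc1OCC=C
F4 | step 2 | 5-hydroxy-7-methoxy-6,8-di(prop-2-en-1-yl)-4H-chromen-4-one | COc1c(CC=C)c(O)c2c(=O)ccoc2c1CC=C
F5 | step 7 | racemic 2-{4-[(tert-butyldimethylsilyl)oxy]-3-methoxyphenyl}-5-hydroxy-7-methoxy-6,8-bis(3-methylbut-2-en-1-yl)-2,3-dihydro-4H-chromen-4-one | COc1cc(C2CC(=O)c3c(O)c(CC=C(C)C)c(OC)c(CC=C(C)C)c3O2)ccc1O[Si](C)(C)C(C)(C)C
F6 | step 7 | (2R,4R)-2-{4-[(tert-butyldimethylsilyl)oxy]-3-methoxyphenyl}-7-methoxy-6,8-bis(3-methylbut-2-en-1-yl)chromane-4,5-diol | COc1cc([C@H]2C[C@@H](O)c3c(O)c(CC=C(C)C)c(OC)c(CC=C(C)C)c3O2)ccc1O[Si](C)(C)C(C)(C)C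
F0 | step 8 | none | none
A1 | alternative 1 | (E)-1-[2,6-dihydroxy-4-methoxy-3,5-bis(3-methylbut-2-en-1-yl)phenyl]-3-(4-hydroxy-3-methoxyphenyl)prop-2-en-1-one | COc1cc(/C=C/C(=O)c2c(O)c(CC=C(C)C)c(OC)c(CC=C(C)C)c2O)ccc1O
A2 | alternative 2 | (2S)-2-{4-[(tert-butyldimethylsilyl)oxy]-3-methoxyphenyl}-5-hydroxy-6,8-diiodo-7-methoxy-2,3-dihydro-4H-chromen-4-one | COc1cc([C@@H]2CC(=O)c3c(O)c(I)c(OC)c(I)c3O2)ccc1O[Si](C)(C)C(C)(C)C
A3 | alternative 3 | (2S)-2-{4-[(tert-butyldimethylsilyl)oxy]-3-methoxyphenyl}-6-(2-diazo-5-methylhex-4-enoyl)-2,3-dihydro-4H-pyran-4-one | COc1cc([C@@H]2CC(=O)C=C(O2)C(=O)C(=[N+]=[N-])CC=C(C)C)ccc1O[Si](C)(C)C(C)(C)C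
A4 | alternative 3 | 1-methoxy-5-methylhex-4-en-1-yne | COC#CCC=C(C)C
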